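**Retrosynthetic overview**
1. Target ⇐ selective epoxidation of the strained E ring alkene, C14 acetylation and C8 methylenation of a trans-fused bicyclo[7.2.0]undecenone.
2. Nine-membered ring ⇐ Grob fragmentation (C4–C8 cleavage) of a cyclobutane-fused cis-hydrindane 1,3-diol monomesylate, then epimerisation of C9 to the trans fusion.
3. C11 quaternary centre and the whole C12–C15 chain ⇐ photochemical hydroalkylation (hydrogen-atom transfer / SH2) of an exocyclic methylenecyclobutane with a bromo-diol made from (R)-α-hydroxy-γ-butyrolactone (source of C14).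
4. Cyclopentane ⇐ homoenolate 1,2-addition (C7–C8) and ketyl–olefin cyclisation (C4–C5); cyclobutane ⇐ intramolecular enolate alkylation of 10-chlorocarvone; cyclohexane and C1 ⇐ (R)-carvone.
5. Ring order: six-membered (bought) → four → five → nine (shared bond of the six/five system broken) → oxirane.

Assumption: atom labels C1–C15 follow caryophyllane numbering of the target (C1/C9 ring fusion, C4–C5 epoxide, C8 bears the exocyclic methylene, C10 cyclobutane CH2, C11 quaternary cyclobutane carbon, C12–C15 side chain), the target being the (1R,4R,5R,9S,11R,14R) isomer; compounds 1, 4 and 10 are bought.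

**Route**

Step 1
Reactants: 1 (R)-(−)-carvone
Product: 2 10-chlorocarvone, (5R)-5-(3-chloroprop-1-en-2-yl)-2-methylcyclohex-2-en-1-one
Conditions: Ca(OCl)2, solid CO2, CH2Cl2/H2O, 0 → 20 °C
Reagents that add atoms: calcium hypochlorite, [Ca+2].[O-]Cl.[O-]Cl
Why: Ene-type allylic chlorination by HOCl made in the flask attacks only the electron-rich 1,1-disubstituted alkene (the enone alkene is deactivated) and leaves the C1 stereocentre bought with carvone untouched.

Step 2
Reactants: 2 10-chlorocarvone
Product: 3 (1R,6R)-3-methyl-7-methylidenebicyclo[4.2.0]oct-3-en-2-one (cis-fused)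
Conditions: LiN(i-Pr)2 (1.1 equiv), THF, −78 °C; then DMPU, −78 → 0 °C, 0.02 M
Reagents that add atoms: none
Why: Kinetic α′-deprotonation gives the cross-conjugated enolate whose carbon C9 displaces the allylic chloride in a 4-exo-tet intramolecular enolate alkylation (SN2 and SN2′ give the same methylenecyclobutane), the four-membered ring can only close cis so C9 is set by C1, and O-alkylation is excluded because it would give a bridgehead enol ether.

Step 3
Reactants: 3 bicyclic enone; 4 2-(2-bromoethyl)-1,3-dioxolane
Product: 6 spiro-lactol (cyclic hemiacetal between C8–O and C5), via acetal alcohol 5 (not isolated)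
Conditions: 4, Mg, THF, 20 °C; then CeCl3, 3, THF, −78 °C; then 1 M HCl, THF, 0 → 20 °C
Reagents that add atoms: water, O
Why: Cerium-assisted Grignard 1,2-addition of the homoenolate reagent to the enone carbonyl occurs on the face away from the cyclobutane, and acid hydrolysis of the dioxolane frees the aldehyde, which is trapped at once by the tertiary hydroxyl as a five-membered lactol that shields the acid-labile tertiary allylic alcohol.

Step 4
Reactants: 6 spiro-lactol
Product: 8 tricyclic cis-1,3-diol, via hydroxy aldehyde 7 (not isolated)
Conditions: SmI2 (3 equiv), HMPA, t-BuOH (2 equiv), THF, 0 → 20 °C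
Reagents that add atoms: none
Why: SmI2 reduces the ring-opened aldehyde to a ketyl that adds 5-exo-trig to C4 of the ring alkene (ketyl–olefin reductive cyclisation, necessarily cis-fused, creating the angular-methyl quaternary carbon), the samarium-bound oxygen lies anti to the developing C3 radical in the chair-like transition state so the C5 hydroxyl ends up cis to the C4 methyl, and the C3 radical is then reduced and protonated.

Step 5
Reactants: 8 tricyclic cis-1,3-diol
Product: 9 C5 monomesylate
Conditions: MsCl (1.2 equiv), Et3N, CH2Cl2, −20 → 0 °C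
Reagents that add atoms: methanesulfonyl chloride, CS(Cl)(=O)=O
Why: Sulfonylation takes the only secondary hydroxyl (C5) while the tertiary C8 hydroxyl is inert, with no change at any stereocentre.

Step 6
Reactants: 10 (R)-α-hydroxy-γ-butyrolactone
Product: 11 (3R)-4-methylpentane-1,3,4-triol
Conditions: MeMgBr (3.5 equiv), THF, 0 → 20 °C; then aq. NH4Cl
Reagents that add atoms: methylmagnesium bromide, C[Mg]Br
Why: Double Grignard addition to the lactone carbonyl builds the C15 carbinol, and the magnesium alkoxide formed first at the α-hydroxyl suppresses enolisation so the bought C14 stereocentre is kept.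

Step 7
Reactants: 11 (3R)-4-methylpentane-1,3,4-triol
Product: 12 (3R)-5-bromo-2-methylpentane-2,3-diol
Conditions: CBr4, PPh3, THF, 0 °C
Reagents that add atoms: carbon tetrabromide, BrC(Br)(Br)Br
Why: Appel bromination with the bulky phosphonium reagent is selective for the primary hydroxyl and does not touch C14.

Step 8
Reactants: 9 C5 monomesylate; 12 (3R)-5-bromo-2-methylpentane-2,3-diol (1.5 equiv)
Product: 13 coupled mesylate triol with the C11 quaternary centre
Conditions: Ir[dF(CF3)ppy]2(dtbbpy)PF6 (2 mol %), Co(dmgH)2(py)Cl (5 mol %), Fe(OEP)Cl (5 mol %), (Me3Si)3SiOH (1.6 equiv), Na2CO3 (0.5 equiv), acetone/t-BuOH, 450 nm LEDs, 25 °C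
Reagents that add atoms: none
Why: Proposed new method: a photochemical hydrogen-atom-transfer/SH2 hydroalkylation in which the excited iridium photocatalyst oxidises the silanolate of (Me3Si)3SiOH to a silyl radical (after Brook shift) that abstracts bromine from 12, the primary C12 radical is held on divalent iron porphyrin as an alkyl–iron species, the reduced photocatalyst turns divalent cobalt into monovalent cobalt that takes up the silanol proton to give a cobalt hydride, this hydride transfers a hydrogen atom to the exocyclic CH2 of 9 (Markovnikov) to give the tertiary cyclobutyl radical at C11, and that radical displaces iron at carbon (SH2) from the convex face of the cis-fused bicyclo[4.2.0] unit, anti to C2, so that the new methyl is cis to C2 and C12 is cis to H-1 (11R); the closest known reaction types are the photochemical iron-porphyrin SH2 cross-coupling of alkyl bromides with tertiary radicals and the thermal metal-hydride hydroalkylation of 1,1-disubstituted alkenes with alkyl halides.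

Step 9
Reactants: 13 coupled mesylate triol
Product: 15 trans-fused nine-membered ketone diol, via cis-fused ketone 14 (not isolated)
Conditions: KOt-Bu (4 equiv), THF/t-BuOH, 0 → 40 °C
Reagents that add atoms: none
Why: Grob fragmentation of the C8 alkoxide breaks the C4–C8 bond antiperiplanar to C5–OMs in a concerted, stereospecific step so the cis relation of mesylate and C4 methyl becomes the E alkene of the nine-membered ring, and the excess base then epimerises C9 (α to the new ketone) to the more stable trans ring fusion, as is known for the parent caryophyllene ketone.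

Step 10
Reactants: 15 trans-fused nine-membered ketone diol
Product: 16 diene diol (C8 exocyclic methylene)
Conditions: Ph3PCH3Br (5 equiv), KOt-Bu (4.8 equiv), THF, 0 → 50 °C
Reagents that add atoms: methyltriphenylphosphonium bromide, C[P+](c1ccccc1)(c1ccccc1)c1ccccc1.[Br-]
Why: Wittig methylenation of the ring ketone with excess ylide (the free hydroxyls are only deprotonated) installs the exocyclic methylene, and C9 is already in its thermodynamic trans configuration so the basic medium cannot erode it.

Step 11
Reactants: 16 diene diol
Product: 17 diene 14-acetate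
Conditions: Ac2O, pyridine, DMAP (cat.), CH2Cl2, 0 → 20 °C
Reagents that add atoms: acetic anhydride, CC(=O)OC(C)=O
Why: DMAP-catalysed acylation esterifies the secondary C14 hydroxyl and leaves the hindered tertiary C15 hydroxyl free, with retention at C14.

Step 12
Reactants: 17 diene 14-acetate
Product: 18 target, CNP0157071.3
Conditions: mCPBA (1.05 equiv), NaHCO3, CH2Cl2, −10 → 0 °C
Reagents that add atoms: 3-chloroperoxybenzoic acid (mCPBA), OOC(=O)c1cccc(Cl)c1
Why: Prilezhaev epoxidation is far faster at the strained E-trisubstituted ring alkene than at the exocyclic 1,1-disubstituted alkene, and the peracid attacks the exposed outer face of the dominant ring conformer as in the epoxidation of β-caryophyllene to caryophyllene oxide, setting C4 and C5 (4R,5R) under control of C1 and C9.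

**Compound list**
1 | (R)-(−)-carvone, (5R)-2-methyl-5-(prop-1-en-2-yl)cyclohex-2-en-1-one | CC1=CC[C@H](CC1=O)C(C)=C | starting material
2 | 10-chlorocarvone, (5R)-5-(3-chloroprop-1-en-2-yl)-2-methylcyclohex-2-en-1-one | CC1=CC[C@H](CC1=O)C(=C)CCl | intermediate
3 | (1R,6R)-3-methyl-7-methylidenebicyclo[4.2.0]oct-3-en-2-one, cis-fused | CC1=CC[C@H]2C(=C)C[C@H]2C1=O | intermediate
4 | 2-(2-bromoethyl)-1,3-dioxolane | BrCCC1OCCO1 | starting material
5 | acetal alcohol: 2-[2-(1,3-dioxolan-2-yl)ethyl]-3-methyl-7-methylidenebicyclo[4.2.0]oct-3-en-2-ol, new chain anti to the cyclobutane, hydroxyl cis to it | CC1=CC[C@H]2C(=C)C[C@H]2[C@]1(O)CCC1OCCO1 | intermediate (not isolated)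
6 | spiro-lactol: oxolan-2-ol spiro-fused at C8 of the bicyclic enol skeleton (hemiacetal carbon C5 as a mixture) | CC1=CC[C@H]2C(=C)C[C@H]2[C@]13CCC(O)O3 | intermediate
7 | hydroxy aldehyde: 3-(2-hydroxy-3-methyl-7-methylidenebicyclo[4.2.0]oct-3-en-2-yl)propanal, open form of 6 | CC1=CC[C@H]2C(=C)C[C@H]2[C@]1(O)CCC=O | intermediate (not isolated)
8 | tricyclic diol (cyclobutane/cyclohexane/cyclopentane, cis-anti-cis): tertiary C8–OH and secondary C5–OH both cis to the angular C4 methyl, exocyclic methylene at C11 | C[C@@]12CC[C@H]3C(=C)C[C@H]3[C@]1(O)CC[C@H]2O | intermediate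
9 | C5 methanesulfonate of 8 | C[C@@]12CC[C@H]3C(=C)C[C@H]3[C@]1(O)CC[C@H]2OS(C)(=O)=O | intermediate
10 | (R)-α-hydroxy-γ-butyrolactone, (3R)-3-hydroxyoxolan-2-one | O[C@@H]1CCOC1=O | starting material
11 | (3R)-4-methylpentane-1,3,4-triol | OCC[C@@H](O)C(C)(C)O | intermediate
12 | (3R)-5-bromo-2-methylpentane-2,3-diol | BrCC[C@@H](O)C(C)(C)O | intermediate
13 | coupled mesylate triol: as 9 but C11 quaternary (11R), methyl cis to C2, (3R)-3,4-dihydroxy-4-methylpentyl chain on the convex face | C[C@@]12CC[C@H]3[C@](C)(CC[C@@H](O)C(C)(C)O)C[C@H]3[C@]1(O)CC[C@H]2OS(C)(=O)=O | intermediate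
14 | cis-fused (4E)-bicyclo[7.2.0]undec-4-en-8-one with the 14,15-diol chain (C9 epimer of 15) | O=C1CC/C=C(\C)CC[C@@H]2[C@H]1C[C@@]2(C)CC[C@@H](O)C(C)(C)O | intermediate (not isolated)
15 | (1R,9S,11R,14R) trans-fused (4E)-bicyclo[7.2.0]undec-4-en-8-one with the 14,15-diol chain | O=C1CC/C=C(\C)CC[C@@H]2[C@@H]1C[C@@]2(C)CC[C@@H](O)C(C)(C)O | intermediate
16 | diene diol: 8-methylidene analogue of 15 | C=C1CC/C=C(\C)CC[C@@H]2[C@@H]1C[C@@]2(C)CC[C@@H](O)C(C)(C)O | intermediate
17 | diene 14-acetate, 15-hydroxy | C=C1CC/C=C(\C)CC[C@@H]2[C@@H]1C[C@@]2(C)CC[C@@H](OC(C)=O)C(C)(C)O | intermediate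
18 | CNP0157071.3, (1R,4R,5R,9S,11R,14R)-14-acetoxy-4,5-epoxy-xeniaphyll-8(19)-en-15-ol | C=C1CC[C@H]2O[C@]2(C)CC[C@@H]2[C@@H]1C[C@@]2(C)CC[C@@H](OC(C)=O)C(C)(C)O | target

**Step count and risks**
Total steps: 12. Longest linear sequence: 10 (steps 1–5 and 8–12); steps 6–7 make the side-chain bromide.

Most likely to fail, first: step 8 (the proposed new coupling). Likely failure modes are net hydrogenation of the alkene or simple reduction of the bromide. The fallback uses known thermal chemistry and a different electrophile. It sets out from 9 and triol 11: I2, PPh3 and imidazole convert 11 into (3R)-5-iodo-2-methylpentane-2,3-diol F1, and 9 and F1 are joined by the known manganese/nickel hydroalkylation of 1,1-disubstituted alkenes with primary alkyl iodides (Mn(dpm)3, Ni(acac)2, PhSiH3, K2CO3, 20 °C, no light), in which the tertiary radical is captured by nickel. The same convex-face preference applies, and the route is rejoined at 13.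

Second: step 4 (ketyl addition to the substituted alkene carbon). Risks are simple reduction or pinacol coupling of the aldehyde, slow lactol opening, and 6-endo closure to a bridged ring.

Third: step 2 (γ-deprotonation and alkylation at C4 to a bicyclo[2.2.2]octenone could compete with cyclobutane closure). The fallback removes the γ-acidity first and sets out from 2. Conjugate addition of PhSH (Et3N) gives the β-phenylthio ketone F2. LiN(i-Pr)2 then deprotonates at C9 and the same 4-exo-tet alkylation gives the bicyclic sulfide F3. mCPBA at −78 °C gives the sulfoxide F4, whose thermal syn-elimination (toluene, 110 °C) restores the enone, and the route is rejoined at 3.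

Further compounds
F1 | step 8 | (3R)-5-iodo-2-methylpentane-2,3-diol | ICC[C@@H](O)C(C)(C)O
F2 | step 2 | β-phenylthio ketone: (5S)-5-(3-chloroprop-1-en-2-yl)-2-methyl-3-(phenylsulfanyl)cyclohexan-1-one | CC1C(Sc2ccccc2)C[C@H](CC1=O)C(=C)CCl
F3 | step 2 | bicyclic sulfide: 3-methyl-7-methylidene-4-(phenylsulfanyl)-cis-bicyclo[4.2.0]octan-2-one | CC1C(Sc2ccccc2)C[C@H]2C(=C)C[C@H]2C1=O
F4 | step 2 | sulfoxide of F3 | CC1C(S(=O)c2ccccc2)C[C@H]2C(=C)C[C@H]2C1=O
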